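**Retrosynthetic overview**

- Target ⇒ bicyclic methoxy peroxyketal (OMe in place of the C3 methyl): a final axial C-methylation of the ring peroxycarbenium ion sets C3.
- Peroxyketal ⇒ butenolide dimethyl ketal + H2O2: ketal perhydrolysis, then intramolecular peroxy-oxa-Michael addition; these two C–O bonds build the 1,2-dioxane (ring B) on the butenolide (ring A) and set C7a.
- Butenolide ⇒ α-silyloxy aldehyde (Z-olefination, lactonisation) ⇒ methyl ketone silyl enol ether + methyl pyruvate (copper–bis(oxazoline) aldol sets C4a).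
- Methyl ketone ⇒ alkyl bromide + pent-3-en-2-one (asymmetric conjugate addition sets the side-chain centre); bromide ⇒ pent-4-yn-1-ol + benzyl chloride (carboalumination fixes the E-alkene).
- Ring order: ring A (lactone) first, ring B (1,2-dioxane) second; the O–O unit enters only two steps from the end.

Assumption: ring positions are numbered as in furo[3,2-c][1,2]dioxin (O1, O2, C3, C4, C4a, O5, C6, C7, C7a).
Assumption: in the two ligand-controlled steps (3 and 5) the ligand antipode written is taken to give the drawn sense; both antipodes are commercial and the sense is checked on the first run.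

**Route**

Step 1
Reactants: 1 pent-4-yn-1-ol; 2 benzyl chloride
Product: 4 (4E)-4-methyl-6-phenylhex-4-en-1-ol, via (E)-alkenylalane 3 (not isolated)
Conditions: Me3Al (3 equiv), Cp2ZrCl2 (0.25 equiv), CH2Cl2, 0 °C to rt; then 2, Pd(PPh3)4 (5 mol%), THF, rt; aq. HCl
Reagents that add atoms: trimethylaluminium, C[Al](C)C
Why: Negishi zirconium-catalysed carboalumination adds Me–Al syn across the alkyne and the zerovalent-palladium cross-coupling of the alkenylalane with the benzyl halide retains that geometry, which fixes the E-trisubstituted alkene.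

Step 2
Reactants: 4 (4E)-4-methyl-6-phenylhex-4-en-1-ol
Product: 5 [(2E)-6-bromo-3-methylhex-2-en-1-yl]benzene
Conditions: CBr4, PPh3, CH2Cl2, 0 °C
Reagents that add atoms: carbon tetrabromide, BrC(Br)(Br)Br
Why: The Appel reaction converts the primary alcohol to the bromide under neutral conditions that leave the alkene untouched.

Step 3
Reactants: 5 [(2E)-6-bromo-3-methylhex-2-en-1-yl]benzene; 6 (3E)-pent-3-en-2-one
Product: 8 (4S,8E)-4,8-dimethyl-10-phenyldec-8-en-2-one, via Grignard reagent 7 (not isolated)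
Conditions: Mg, Et2O, rt; then slow addition to 6, CuBr·SMe2 (5 mol%), (R)-1-[(S)-2-(diphenylphosphino)ferrocenyl]ethyldicyclohexylphosphine (6 mol%), tBuOMe, −75 °C; aq. work-up
Reagents that add atoms: none
Why: Copper-catalysed asymmetric conjugate addition of a primary alkyl Grignard reagent to a linear methyl enone forms the C–C bond and sets the side-chain methyl centre as S under ligand control.

Step 4
Reactants: 8 (4S,8E)-4,8-dimethyl-10-phenyldec-8-en-2-one
Product: 9 {[(4S,8E)-4,8-dimethyl-10-phenyldeca-1,8-dien-2-yl]oxy}trimethylsilane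
Conditions: LiN(iPr)2, Me3SiCl, THF, −78 °C
Reagents that add atoms: chlorotrimethylsilane, C[Si](C)(C)Cl
Why: Kinetic enolisation of the methyl ketone at the unhindered CH3 group with in situ silylation gives the terminal silyl enol ether regioselectively.

Step 5
Reactants: 9 {[(4S,8E)-4,8-dimethyl-10-phenyldeca-1,8-dien-2-yl]oxy}trimethylsilane; 10 methyl pyruvate
Product: 11 methyl (2R,6S,10E)-2,6,10-trimethyl-4-oxo-12-phenyl-2-[(trimethylsilyl)oxy]dodec-10-enoate
Conditions: Cu(OTf)2 (10 mol%), (R,R)-2,2′-isopropylidenebis(4-tert-butyl-2-oxazoline) (11 mol%), THF, −78 °C; neutral work-up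
Reagents that add atoms: none
Why: The Mukaiyama aldol addition to pyruvate chelated on the divalent copper–bis(oxazoline) Lewis acid sets the oxygen-bearing quaternary centre as R by catalyst control, with silyl transfer to the new tertiary alkoxide.

Step 6
Reactants: 11 methyl (2R,6S,10E)-2,6,10-trimethyl-4-oxo-12-phenyl-2-[(trimethylsilyl)oxy]dodec-10-enoate
Product: 12 methyl (2R,6S,10E)-4,4-dimethoxy-2,6,10-trimethyl-12-phenyl-2-[(trimethylsilyl)oxy]dodec-10-enoate
Conditions: MeOSiMe3 (3 equiv), Me3SiOTf (5 mol%), CH2Cl2, −78 °C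
Reagents that add atoms: methoxytrimethylsilane, CO[Si](C)(C)C
Why: Noyori ketalisation under aprotic conditions masks the ketone as its dimethyl ketal without cleaving the tertiary silyl ether or dehydrating the β-oxy ketone.

Step 7
Reactants: 12 methyl (2R,6S,10E)-4,4-dimethoxy-2,6,10-trimethyl-12-phenyl-2-[(trimethylsilyl)oxy]dodec-10-enoate
Product: 13 (2R,6S,10E)-4,4-dimethoxy-2,6,10-trimethyl-12-phenyl-2-[(trimethylsilyl)oxy]dodec-10-enal
Conditions: iBu2AlH (1.2 equiv), CH2Cl2, −78 °C; aq. potassium sodium tartrate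
Reagents that add atoms: none
Why: Low-temperature hydride reduction of the α-silyloxy methyl ester stops at the aldehyde, and the quaternary α-carbon cannot epimerise.

Step 8
Reactants: 13 (2R,6S,10E)-4,4-dimethoxy-2,6,10-trimethyl-12-phenyl-2-[(trimethylsilyl)oxy]dodec-10-enal
Product: 15 (5R)-5-[(4S,8E)-2,2-dimethoxy-4,8-dimethyl-10-phenyldec-8-en-1-yl]-5-methylfuran-2(5H)-one, via Z-enoate 14 (not isolated)
Conditions: (CF3CH2O)2P(O)CH2CO2Me, KN(SiMe3)2, 18-crown-6, THF, −78 °C; then Bu4NF, THF, 0 °C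
Reagents that add atoms: methyl bis(2,2,2-trifluoroethyl)phosphonoacetate, COC(=O)CP(=O)(OCC(F)(F)F)OCC(F)(F)F
Why: Still–Gennari olefination gives the Z-enoate and fluoride desilylation lets the tertiary alkoxide close onto the cis ester (lactonisation) to form the butenolide without touching the quaternary centre.

Step 9
Reactants: 15 (5R)-5-[(4S,8E)-2,2-dimethoxy-4,8-dimethyl-10-phenyldec-8-en-1-yl]-5-methylfuran-2(5H)-one
Product: 17 (4aR,7aR)-3-methoxy-4a-methyl-3-[(2S,6E)-2,6-dimethyl-8-phenyloct-6-en-1-yl]-4,4a,7,7a-tetrahydro-3H-furo[3,2-c][1,2]dioxin-6-one (both C3 epimers), via hydroperoxy ketal 16 (not isolated)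
Conditions: urea·H2O2 (5 equiv), Sc(OTf)3 (10 mol%), MeOH, 0 °C; aq. wash; then Et2NH (0.5 equiv), CF3CH2OH, rt
Reagents that add atoms: hydrogen peroxide (used as urea·H2O2), OO
Why: Acid-catalysed ketal perhydrolysis forms the first C–O bond and the intramolecular 6-exo peroxy-oxa-Michael addition to the butenolide forms the second, the short tether forcing a cis ring fusion so that C7a is set as R from the existing 4aR centre.

Step 10
Reactants: 17 (4aR,7aR)-3-methoxy-4a-methyl-3-[(2S,6E)-2,6-dimethyl-8-phenyloct-6-en-1-yl]-4,4a,7,7a-tetrahydro-3H-furo[3,2-c][1,2]dioxin-6-one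
Product: 18 plakortolide G, (3R,4aR,7aR)-3,4a-dimethyl-3-[(2S,6E)-2,6-dimethyl-8-phenyloct-6-en-1-yl]-4,4a,7,7a-tetrahydro-3H-furo[3,2-c][1,2]dioxin-6-one
Conditions: Me3Al (4 equiv), Me3SiOTf (1.2 equiv), CH2Cl2, −78 to −40 °C
Reagents that add atoms: trimethylaluminium, C[Al](C)C
Why: Proposed new method: the silyl triflate ionises the methoxy peroxyketal (either epimer) to a cyclic peroxycarbenium ion whose favoured half-chair holds the C4a–O lactone bond pseudo-axial and the C4a methyl equatorial, and methyl transfer from aluminium along the axial trajectory on that face puts the new methyl cis to the lactone oxygen and the side chain equatorial (3R), the closest known reactions being Lewis-acid substitutions of cyclic peroxyketals by allylsilanes or silyl enol ethers and axial C-methylation of six-membered oxocarbenium ions by Me3Al.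

**Compound list**

1 | pent-4-yn-1-ol | C#CCCCO | starting material
2 | benzyl chloride | ClCc1ccccc1 | starting material
3 | dimethyl{(1E)-5-[(dimethylalumanyl)oxy]-2-methylpent-1-en-1-yl}alumane | C/C(=C\[Al](C)C)CCCO[Al](C)C | intermediate
4 | (4E)-4-methyl-6-phenylhex-4-en-1-ol | C/C(=C\Cc1ccccc1)CCCO | intermediate
5 | [(2E)-6-bromo-3-methylhex-2-en-1-yl]benzene | C/C(=C\Cc1ccccc1)CCCBr | intermediate
6 | (3E)-pent-3-en-2-one | C/C=C/C(C)=O | starting material
7 | [(4E)-4-methyl-6-phenylhex-4-en-1-yl]magnesium bromide | C/C(=C\Cc1ccccc1)CCC[Mg]Br | intermediate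
8 | (4S,8E)-4,8-dimethyl-10-phenyldec-8-en-2-one | CC(=O)C[C@@H](C)CCC/C(C)=C/Cc1ccccc1 | intermediate
9 | {[(4S,8E)-4,8-dimethyl-10-phenyldeca-1,8-dien-2-yl]oxy}trimethylsilane | C=C(O[Si](C)(C)C)C[C@@H](C)CCC/C(C)=C/Cc1ccccc1 | intermediate
10 | methyl pyruvate (methyl 2-oxopropanoate) | COC(=O)C(C)=O | starting material
11 | methyl (2R,6S,10E)-2,6,10-trimethyl-4-oxo-12-phenyl-2-[(trimethylsilyl)oxy]dodec-10-enoate | COC(=O)[C@](C)(O[Si](C)(C)C)CC(=O)C[C@@H](C)CCC/C(C)=C/Cc1ccccc1 | intermediate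
12 | methyl (2R,6S,10E)-4,4-dimethoxy-2,6,10-trimethyl-12-phenyl-2-[(trimethylsilyl)oxy]dodec-10-enoate | COC(=O)[C@](C)(O[Si](C)(C)C)CC(OC)(OC)C[C@@H](C)CCC/C(C)=C/Cc1ccccc1 | intermediate
13 | (2R,6S,10E)-4,4-dimethoxy-2,6,10-trimethyl-12-phenyl-2-[(trimethylsilyl)oxy]dodec-10-enal | O=C[C@](C)(O[Si](C)(C)C)CC(OC)(OC)C[C@@H](C)CCC/C(C)=C/Cc1ccccc1 | intermediate
14 | methyl (2Z,4R,8S,12E)-6,6-dimethoxy-4,8,12-trimethyl-14-phenyl-4-[(trimethylsilyl)oxy]tetradeca-2,12-dienoate | COC(=O)/C=C\[C@](C)(O[Si](C)(C)C)CC(OC)(OC)C[C@@H](C)CCC/C(C)=C/Cc1ccccc1 | intermediate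
15 | (5R)-5-[(4S,8E)-2,2-dimethoxy-4,8-dimethyl-10-phenyldec-8-en-1-yl]-5-methylfuran-2(5H)-one | O=C1C=C[C@@](C)(CC(OC)(OC)C[C@@H](C)CCC/C(C)=C/Cc2ccccc2)O1 | intermediate
16 | (5R)-5-[(4S,8E)-2-hydroperoxy-2-methoxy-4,8-dimethyl-10-phenyldec-8-en-1-yl]-5-methylfuran-2(5H)-one, both epimers at the ketal carbon | O=C1C=C[C@@](C)(CC(OC)(OO)C[C@@H](C)CCC/C(C)=C/Cc2ccccc2)O1 | intermediate
17 | (4aR,7aR)-3-methoxy-4a-methyl-3-[(2S,6E)-2,6-dimethyl-8-phenyloct-6-en-1-yl]-4,4a,7,7a-tetrahydro-3H-furo[3,2-c][1,2]dioxin-6-one, cis-fused, both C3 epimers | C/C(=C\Cc1ccccc1)CCC[C@H](C)CC1(OC)C[C@@]2(C)OC(=O)C[C@H]2OO1 | intermediate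
18 | plakortolide G, (3R,4aR,7aR)-3,4a-dimethyl-3-[(2S,6E)-2,6-dimethyl-8-phenyloct-6-en-1-yl]-4,4a,7,7a-tetrahydro-3H-furo[3,2-c][1,2]dioxin-6-one | C/C(=C\Cc1ccccc1)CCC[C@H](C)C[C@]1(C)C[C@@]2(C)OC(=O)C[C@H]2OO1 | target

**Step count and risks**

Total step count: 10. Longest linear sequence: 10 (from 1).

The three steps most likely to fail:

1. Step 10, the new methylation. The peroxide may not survive the organoaluminium reagent, or the ketal may ionise with ring opening. The fallback uses known chemistry, sets out from 15 and comes back at 18. Mild acid hydrolysis (pyridinium tosylate, aqueous acetone) gives the keto butenolide (5R)-5-[(4S,8E)-4,8-dimethyl-2-oxo-10-phenyldec-8-en-1-yl]-5-methylfuran-2(5H)-one F1. Non-basic Takai–Lombardo methylenation (Zn, CH2Br2, TiCl4, THF) gives the 1,1-disubstituted alkene (5R)-5-[(4S,8E)-4,8-dimethyl-2-methylidene-10-phenyldec-8-en-1-yl]-5-methylfuran-2(5H)-one F2. Isayama–Mukaiyama hydroperoxysilylation (Co(thd)2 cat., thd = 2,2,6,6-tetramethylheptane-3,5-dionate, Et3SiH, O2, ClCH2CH2Cl, rt) converts the more reactive 1,1-disubstituted alkene to the tertiary silyl peroxide (5R)-5-methyl-5-{(4S,8E)-2,4,8-trimethyl-10-phenyl-2-[(triethylsilyl)peroxy]dec-8-en-1-yl}furan-2(5H)-one F3, as both epimers. Bu4NF followed by Et2NH in CF3CH2OH frees the hydroperoxide, which closes onto the butenolide to give 18 together with its C3 epimer (3S,4aR,7aR)-3,4a-dimethyl-3-[(2S,6E)-2,6-dimethyl-8-phenyloct-6-en-1-yl]-4,4a,7,7a-tetrahydro-3H-furo[3,2-c][1,2]dioxin-6-one F4, removed by HPLC. This route gives no control at C3.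

2. Step 9, the perhydrolysis and peroxy-Michael ring closure. The mixed ketal may form incompletely or the hindered ketal hydroperoxide may add slowly. The fallback sets out from 15 and comes back at 17. Ethereal H2O2 with catalytic BF3·OEt2 converts the ketal to the geminal dihydroperoxide (5R)-5-[(4S,8E)-2,2-dihydroperoxy-4,8-dimethyl-10-phenyldec-8-en-1-yl]-5-methylfuran-2(5H)-one F5, which offers two equivalent nucleophiles. Et2NH in CF3CH2OH closes it to (4aR,7aR)-3-hydroperoxy-4a-methyl-3-[(2S,6E)-2,6-dimethyl-8-phenyloct-6-en-1-yl]-4,4a,7,7a-tetrahydro-3H-furo[3,2-c][1,2]dioxin-6-one F6. Acid-catalysed exchange in MeOH (pyridinium tosylate) replaces the exocyclic hydroperoxy group by methoxy and returns 17.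

3. Step 3, the catalytic conjugate addition. A functionalised Grignard reagent may give lower enantioselectivity or some 1,2-addition. The fallback is auxiliary-controlled; it sets out from 5 (through 7) and comes back at 8. (4S)-4-Phenyl-1,3-oxazolidin-2-one is N-acylated (n-BuLi, crotonyl chloride) to (4S)-3-[(2E)-but-2-enoyl]-4-phenyl-1,3-oxazolidin-2-one F7. Addition of 7 with CuBr·SMe2 in THF/Me2S at −78 °C, anti to the phenyl group of the chelated imide, gives (4S)-3-[(3S,7E)-3,7-dimethyl-9-phenylnon-7-enoyl]-4-phenyl-1,3-oxazolidin-2-one F8. Me3Al with MeNHOMe·HCl gives the Weinreb amide (3S,7E)-N-methoxy-N,3,7-trimethyl-9-phenylnon-7-enamide F9, and MeMgBr converts it to 8.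

Further compounds
F1 | step 10 | (5R)-5-[(4S,8E)-4,8-dimethyl-2-oxo-10-phenyldec-8-en-1-yl]-5-methylfuran-2(5H)-one | O=C1C=C[C@@](C)(CC(=O)C[C@@H](C)CCC/C(C)=C/Cc2ccccc2)O1
F2 | step 10 | (5R)-5-[(4S,8E)-4,8-dimethyl-2-methylidene-10-phenyldec-8-en-1-yl]-5-methylfuran-2(5H)-one | O=C1C=C[C@@](C)(CC(=C)C[C@@H](C)CCC/C(C)=C/Cc2ccccc2)O1
F3 | step 10 | (5R)-5-methyl-5-{(4S,8E)-2,4,8-trimethyl-10-phenyl-2-[(triethylsilyl)peroxy]dec-8-en-1-yl}furan-2(5H)-one, both epimers at the peroxide carbon | O=C1C=C[C@@](C)(CC(C)(OO[Si](CC)(CC)CC)C[C@@H](C)CCC/C(C)=C/Cc2ccccc2)O1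
F4 | step 10 | (3S,4aR,7aR)-3,4a-dimethyl-3-[(2S,6E)-2,6-dimethyl-8-phenyloct-6-en-1-yl]-4,4a,7,7a-tetrahydro-3H-furo[3,2-c][1,2]dioxin-6-one | C/C(=C\Cc1ccccc1)CCC[C@H](C)C[C@@]1(C)C[C@@]2(C)OC(=O)C[C@H]2OO1
F5 | step 9 | (5R)-5-[(4S,8E)-2,2-dihydroperoxy-4,8-dimethyl-10-phenyldec-8-en-1-yl]-5-methylfuran-2(5H)-one | O=C1C=C[C@@](C)(CC(OO)(OO)C[C@@H](C)CCC/C(C)=C/Cc2ccccc2)O1
F6 | step 9 | (4aR,7aR)-3-hydroperoxy-4a-methyl-3-[(2S,6E)-2,6-dimethyl-8-phenyloct-6-en-1-yl]-4,4a,7,7a-tetrahydro-3H-furo[3,2-c][1,2]dioxin-6-one, both C3 epimers | C/C(=C\Cc1ccccc1)CCC[C@H](C)CC1(OO)C[C@@]2(C)OC(=O)C[C@H]2OO1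
F7 | step 3 | (4S)-3-[(2E)-but-2-enoyl]-4-phenyl-1,3-oxazolidin-2-one | C/C=C/C(=O)N1C(=O)OC[C@@H]1c1ccccc1
F8 | step 3 | (4S)-3-[(3S,7E)-3,7-dimethyl-9-phenylnon-7-enoyl]-4-phenyl-1,3-oxazolidin-2-one | O=C1OC[C@H](c2ccccc2)N1C(=O)C[C@@H](C)CCC/C(C)=C/Cc3ccccc3
F9 | step 3 | (3S,7E)-N-methoxy-N,3,7-trimethyl-9-phenylnon-7-enamide | CON(C)C(=O)C[C@@H](C)CCC/C(C)=C/Cc1ccccc1
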